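I decide to follow this flask by one rate, the loss of electrophile per unit of electrophile, and to leave its concentrations aside.

electrophile 0.40 M (fed, over 8.0 h); nucleophile 0.600 M; protic impurity 0.400 M; solid base 0.320 M; time 8.0 d

    electrophile + protic impurity → quenched substrate (k1 = 1.45 × 10⁻⁵ L mol⁻¹ s⁻¹)
    acid set free + free base ⇌ salt of the base, settled at all times (K2 = 7.86 L mol⁻¹)
    solid base ⇌ free base, rate k3*(cs3 - [free base]) while solid is left; crystals form when [free base] > cs3 (cs3 = 0.16 M, k3 = 1.20 × 10⁻⁵ s⁻¹)
    nucleophile + acid set free ⇌ protonated nucleophile, settled at all times (K4 = 5200 L mol⁻¹)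
    electrophile + nucleophile → acid set free + product (k5 = 7.77 × 10⁻⁶ L mol⁻¹ s⁻¹)

- part of the electrophile that has reacted at 8.0 d
- share of the unused nucleophile that is free and not bound as protonated nucleophile, at 8.0 d

Electrophile, once fed in, goes two ways: to product with the nucleophile and to quenched substrate with the protic impurity. At the charged amounts the nucleophile term is 4.66 × 10⁻⁶ s⁻¹ and the impurity term 5.80 × 10⁻⁶ s⁻¹. Their sum, 1.05 × 10⁻⁵ s⁻¹, is the loss coefficient, a pseudo-first-order constant, and it starts with a half-life of 0.767 d. At the charged amounts, equal rate constants would give the impurity 40.0% of the electrophile, which is my zero of the scale, but its larger constant lifts that starting share to 55.4%.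

Now let the whole charge split so. The impurity term falls to a fraction 0.446 of its start. The nucleophile term falls to 0.406, because each product costs two nucleophiles: the acid set free binds the nucleophile with a constant of 5200 L mol⁻¹, far above the 7.86 L mol⁻¹ of the free base. The coefficient thus ends near 4.48 × 10⁻⁶ s⁻¹, slower by a factor 2.34. Counted from the middle of the feed, the flask has 7.83 d. The end coefficient then gives 95.2% reacted, and the mean of start and end gives 99.4%. I commit to that range, with 57.7% of the unused nucleophile free.

The forecast says 98% and 60%, a free share above mine, on the ground that “each product formed removes two free nucleophiles”. The flask gives 97.9% and 59.8%.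

At 8.00 d this flask holds 42.7% of its nucleophile and 45.2% of its impurity, so its coefficient stands at 4.61 × 10⁻⁶ s⁻¹, down by a factor 2.27, with a half-life of 1.74 d. At the same time the neighbour charged with 1.0 M of electrophile holds 1.99% of its nucleophile and 1.71% of its impurity; its coefficient is 1.92 × 10⁻⁷ s⁻¹, its half-life 41.8 d, and 30.8% of its electrophile stands unused. Ten times the time takes the first flask's electrophile from 2.13% to 0%, its product from 43.0% to 43.9%, and its nucleophile from 42.7% to 41.5%.

All constants were chosen freely; no experiment stands behind them.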